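Late in a run I watched one quantity, the share of Sbt.Rgt in what had become Sbt.Rgt or Sid, and asked where it would come to rest.

all flasks: Ctl 5 mol%; Rgt2 580 mM

| charge | Sbt | Rgt | temperature | remark | time |
|---|---|---|---|---|---|
| south-west | 2 M | 0.55 equiv | −5 °C | run made earlier |  |
| north-west | 2 M | 0.83 equiv | 25 °C | run made earlier |  |
| south | 1 M | 1.1 equiv | −5 °C | run made earlier |  |
| summer | 2.0 M | 1.10 equiv | 0 °C |  | 80 min |
| spring | 2.0 M | 1.10 equiv |  | at 50 °C until 15 min, from then on at 0 °C | 80 min |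
| noon | 2.0 M | 1.10 equiv | 50 °C |  | 80 min |
| winter | 2.0 M | 1.10 equiv | 25 °C |  | 80 min |

- south-west (time / min: Sbt.Rgt / %, Sid / %, Sbt / %): 12.0: 8.0, 3.6, 89.5; 25.0: 12.7, 6.0, 81.3; 40.0: 16.7, 7.3, 77.5; 50.0: 16.2, 8.8, 76.0; 60.0: 18.1, 8.9, 73.4
- north-west (time / min: Sbt.Rgt / %, Sid / %, Sbt / %): 2.00: 21.8, 13.7, 65.5; 4.00: 22.8, 20.3, 55.4; 8.00: 16.0, 32.7, 49.8; 15.0: 12.5, 39.0, 49.5; 20.0: 11.7, 41.4, 47.6
- south (time / min: Sbt.Rgt / %, Sid / %, Sbt / %): 6.00: 4.3, 1.1, 93.0; 15.0: 8.0, 5.1, 86.7; 30.0: 12.8, 8.0, 76.4; 50.0: 18.8, 8.9, 71.8; 60.0: 21.8, 10.1, 70.5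

(scatter of a reading: 1 percentage point)

- the flask with the highest share of Sbt.Rgt in all that became Sbt.Rgt or Sid ("all alike" if they lie within 1.5 percentage points) (summer / spring / noon / winter / all alike)
- share of Sbt.Rgt in all that became Sbt.Rgt or Sid, summer
- share of Sbt.Rgt in all that became Sbt.Rgt or Sid, spring
- share of Sbt.Rgt in all that became Sbt.Rgt or Sid, noon
- share of Sbt.Rgt in all that became Sbt.Rgt or Sid, winter

- reactions considered so far: Sbt + Rgt <-> Sbt.Rgt; Sbt + Rgt <-> Sid; Sbt.Rgt + Ctl <-> Sid + Ctl; 2 Rgt -> Tgt; Ctl + Rgt2 <-> Ctl.Rgt2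

| run | share, last reading but one | share, last reading |
|---|---|---|
| south-west | 64.8 % | 67.0 % |
| south | 67.9 % | 68.3 % |
| north-west | 24.3 % | 22.0 % |

In the cold runs, at −5 °C, the two products grew side by side at about the cold share, 67.0 %. In the north-west run, at 25 °C, the share fell from 61.4 % at 2.00 min to 32.9 % at 8.00 min, and then slowed. I took its last reading, a single scattered one, as my estimate of the resting share, the mixture Sbt.Rgt and Sid reach once Ctl turns one into the other: kinetic control in the cold, thermodynamic control here.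

But was it at rest? The excess over 22.0 % shrank with a relaxation time of 4.65 min, so the last reading came after 4.31 such times. Winter, at 80 min, gets 17.2 of them, so I said 22.0 % there. I said the same for noon, although the resting share may shift at 50 °C, and the runs cannot compute that.

Spring gets 3.23 relaxation times before cooling even at the 25 °C pace, which leaves 1.8 percentage points of excess. But Rgt may go on feeding at the cold share after the change. A feed of 1.6 points, the north-west run's last gain, lifts spring to 23.4 %.

Summer, at 0 °C, is warmer than the cold runs and may lie somewhat below 67.0 %, yet the gap of 45 points dwarfs the margin of 1.5 points, so I put summer highest.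

The forecast, slightly apart from my numbers, named summer, with 62 % for summer, 24 % for spring, 23 % for noon and 20 % for winter, reasoning that “Cooling then freezes that mixture”.

The flasks gave summer highest: summer 62.9 %, spring 21.8 %, noon 19.8 %, winter 18.7 %.

    Sbt + Rgt ⇌ Sbt.Rgt (K = 3.50 /M, k = 0.00260 /M/s, Ea = 67.0 kJ/mol, ΔH = −23.0 kJ/mol)
    Sbt + Rgt ⇌ Sid (K = 15.0 /M, k = 0.00110 /M/s, Ea = 66.0 kJ/mol, ΔH = −25.0 kJ/mol)
    Sbt.Rgt + Ctl ⇌ Sid + Ctl, rate k3*[Ctl]*[Sbt.Rgt] forward; the back reaction follows from the equilibrium constant (k = 0.0450 /M/s, Ea = 68.0 kJ/mol)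
    2 Rgt → Tgt (k = 0.00160 /M/s, Ea = 48.0 kJ/mol)
    Ctl + Rgt2 ⇌ Ctl.Rgt2, settled at all times (K = 1.70 /M, ΔH = −80.0 kJ/mol)
    (constants at 25 °C)

In spring the forward rates favoured Sbt.Rgt over Sid by 2.4 just after the start and still by 2.3 at 80.0 min, yet at the change, 15.0 min, the share already stood at 19.7 %. Free Ctl then went from 92.6 % to 5.94 % of its charge by the end, and the share in spring closed at 21.8 %, still not at rest, for it stood at 18.5 % after 800 min; its nearness to my estimate of 22.0 %, one reading at 25 °C, was coincidence. For the neighbour flask, spring left until 5.0 h, my estimate of the resting share again says about 22.0 %. The computed flask gives 20.6 %, less than that estimate, with 1.5 % of the Rgt charge left free.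

(The earlier runs and the new flask stem from a simulated flask on assumed constants; scatter was added.)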